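Atom labels used throughout: ring carbons C1–C10 as in the germacrane skeleton (C1 ketone, C4–C5 epoxide, C6 lactone CH–O, C7 butenolide β-carbon, C8 methacrylate, C9 hydroxyl, C10 CH–CH3). C11 is the butenolide α-carbon, C12 the lactone carbonyl, C13 the acetoxymethyl carbon. O6–O9 are the oxygens on C6–C9. Eight-membered intermediates keep these labels.

## The problem

The target is a ten-membered carbocycle with a butenolide fused across C6–C7 (ring oxygen on C6, C7=C11, C11 carrying CH2OAc), a cis-fused trisubstituted epoxide at C4–C5, a C1 ketone, a C10 methyl, a free C9 hydroxyl and a C8 methacrylate. Its six stereocentres form two triads, C4–C5–C6 and C8–C9–C10, separated by the trigonal C7 on one side and C1–C3 on the other, so configuration must be relayed across a ring. Inside each triad control is available: an oxygen at C6 is allylic to C4=C5, C8 and C9 are vicinal and can arrive together, and C10 is α to the C1 ketone and can equilibrate. The hard relation is C9 against C6, and the C8/C9 oxygens are trans and differently acylated. Little rough treatment is tolerated: the epoxide is acid-labile; C6–H is the γ-hydrogen of the butenolide beside the epoxide, so base risks elimination; the C9 hydroxyl is β to the ketone; and two esters are present. Direct closure of a ten-membered ring is a further classical difficulty. The enabling feature is that C1 and C7 are carbonyl-level carbons in a 1,5-relation across C10–C9–C8, with vicinal oxygens on C8 and C9. That is the retron of a de Mayo reaction: removing C8–C9 and joining C7 to C10 leaves an eight-membered 2-methyl-1,3-dione with the carbon skeleton of 1,5-dimethylcycloocta-1,5-diene.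

## Retrosynthesis

**23 ⇒ 21 + 22.** The C8–O ester bond is cut so that it forms with inversion. A cyclic enediol partner can only deliver C8 and C9 cis, and the target has them trans, so one centre must be inverted. C9 is β to the C1 ketone, where an activated oxygen would eliminate. C8 is allylic to the butenolide double bond and is the better SN2 site. A Mitsunobu reaction of cis-diol 21 with methacrylic acid 22 inverts C8 and installs the ester in one step. It must be selective for C8 over C9.

**21 ⇒ 20 ⇒ 19 ⇒ 18.** These are functional-group changes only: the diol comes from acetonide 20, the acetate from alcohol 19, and the alcohol from PMB ether 18. Acetylating C13 while C8 and C9 are still tied in the acetonide avoids any selection among three hydroxyls. The cost is an acid-mediated ketal cleavage in the presence of the epoxide.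

**18 ⇒ 17 ⇒ 12 + 16.** The butenolide is cut at C7=C11 (intramolecular Horner–Wadsworth–Emmons) and at the C6–O ester bond. C13 comes with the phosphonate, because the α-position of a β,γ-fully substituted butenolide is hard to functionalise later. Acid 16 is made from allyl phosphonoacetate 13 and chloromethyl ether 14 through 15. The esterification of 12 with 16 is run as a Mitsunobu reaction so that it also inverts C6 (reason in the next paragraph). The olefination must choose the adjacent C7 ketone over C1, which ring size guarantees.

**12 ⇒ 8 + 9 (key step).** C7–C8 and C9–C10 are cut and C7–C10 is rejoined. This removes the medium ring, both C8/C9 oxygens and two C–C bonds at once. It leaves an eight-membered β-acyloxy enone 8 and 2,2-dimethyl-1,3-dioxole 9, with cyclobutane 10 and cyclobutanol 11 as transient intermediates. Two features of 8 decide whether the step can give 12.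

- **Which enol reacts.** A free enol ester of the unsymmetrical dione would form mainly at the less hindered oxygen on C1, and ring expansion would then occur on the wrong side. O6 is therefore tied to the C7 enol oxygen as a cyclic carbonate. Only the five-membered ring can form, which fixes the double bond at C7=C10.
- **Which face reacts.** The carbonate holds O6 in the enone plane and forces the C3–C5 bridge onto one face. The dioxole must add to the other face, the one anti to the C6–O bond. With the dioxolane turned away from the carbocycle, this gives the required C9 configuration only if C6 is epimeric to the target. Hence 8 is the 6-epi compound, and C6 is corrected in step 11 at no extra step.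

**8 ⇒ 7 ⇒ 6.** The epoxide is cut back to the alkene of 7, and the carbonate to hydroxy dione 6. The rigid carbonate-locked bicycle of 7 exposes only the outer face of C4=C5, which is the face that gives the target's epoxide. C6 thus controls C4, C5 and C9 through one template.

**6 ⇒ 5 ⇒ 4 ⇒ 3 ⇒ 2 ⇒ 1.** The C6 hydroxyl is cut (asymmetric hydroxylation of the achiral dianion of dione 5). The dione is traced to α,β-epoxy ketone 4, epoxy alcohol 3 and allylic alcohol 2, which is the allylic oxidation product of diene 1. All ten ring carbons of 5 and both methyls come from 1.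

## Roads not taken

**Alternative 1:** The cut is at C6–C7 and at the lactone C12–O bond. In the forward step a vinylchromium centre, generated at C7 from an iodide cis to the C12 ester (CrCl2, catalytic NiCl2), adds to a C6 epoxy aldehyde. This closes the ten-membered ring, and the C6 alkoxide lactonises to give A1, the 9-O-triethylsilyl ether of the target.
- Merits: it is convergent, it needs no photochemistry and no inversion, the stereocentres are set by acyclic methods, and A1 is one deprotection from the target.
- Weak points: C6 is created during the macrocyclisation, where Felkin and chelation control by the epoxide oxygen compete. The tetrasubstituted vinyl iodide is hindered. The ring closure is entropically demanding and is done with the methacrylate, the β-silyloxy ketone and the epimerisable C10 already in place.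
- Comparison: this road is probably shorter and ends closer to the target. The chosen plan offers in return that no macrocyclisation is needed and that one stereocentre (C6) is relayed to C4, C5 and C9 on a rigid template.

**Alternative 2:** The cut is at C2–C3. In the forward step a ten-membered β-keto lactone, with its ester oxygen on C5 beside an isopropenyl group, undergoes Carroll rearrangement with loss of CO2. This forms C2–C3 and the C4=C5 alkene and gives carbocycle A2, the (4Z)-cyclodecenone butenolide.
- Merits: the ring is first closed as a lactone, which is easier than carbocyclisation, and the alkene geometry follows from the cyclic transition state.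
- Weak points: the epoxide still has to be put on the ten-membered alkene of A2, where facial control is uncertain. The enolisation or heating needed for the rearrangement endangers the C9 silyloxy group β to the ketone. A2 is still four or more steps from the target.
- Comparison: ring formation is more reliable here than a photochemical step. The chosen plan makes the epoxide on an eight-membered ring where the face is predictable.

**Alternative 3:** The cut is at C8–C9. In the forward step SmI2 couples a C8 aldehyde on the butenolide with a C9 aldehyde to give macrocyclic diol A3.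
- Merits: both carbinol centres and the ring form in one step, and a trans diol would make the inversion at C8 unnecessary.
- Weak points: pinacol cyclisations tend to give cis diols. The C8 aldehyde is conjugated through the butenolide and the allylic acetate is reducible, so divalent samarium has competing sites. A3 still needs differentiation of the two hydroxyls, PMB removal and oxidation at C1.
- Comparison: both plans must differentiate O8 from O9. The chosen plan exposes no reducible end-game functionality to a reductant and makes the ring by expansion, not cyclisation.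

Key step: step 8

## Assumptions

- Commercial 1,5-dimethylcycloocta-1,5-diene is used as the 1,5-isomer, freed of the 1,6-isomer that accompanies technical material.
- The sense of induction of the chiral oxaziridine on the dianion of 5 cannot be predicted with confidence. The reagent enantiomer is chosen to deliver (4S)-6.
- C10 is assumed to settle in the natural (10S) configuration when the C1 enolate is protonated and left to equilibrate in step 8.

## Route

Step 1
Reactants: 1 1,5-dimethylcycloocta-1,5-diene
Product: 2 (±)-2,6-dimethylcycloocta-2,6-dien-1-ol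
Conditions: SeO2 (0.5 equiv), t-BuOOH, CH2Cl2, rt; 1 in excess
Reagents that add atoms: tert-butyl hydroperoxide, CC(C)(C)OO (oxygen relayed through catalytic selenium dioxide, O=[Se]=O)
Why: Allylic oxidation with SeO2 (ene reaction, then [2,3]-sigmatropic shift) should occur at the ring CH2 next to the methyl-bearing alkene carbon, which becomes C7; the two alkenes of 1 are equivalent and the diene is kept in excess so that only one reacts.

Step 2
Reactants: 2 (±)-2,6-dimethylcycloocta-2,6-dien-1-ol
Product: 3 (±)-1,5-dimethyl-9-oxabicyclo[6.1.0]non-4-en-2-ol (epoxide oxygen syn to the hydroxyl)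
Conditions: VO(acac)2 (cat.), t-BuOOH, toluene, 0 °C to rt
Reagents that add atoms: tert-butyl hydroperoxide, CC(C)(C)OO
Why: Hydroxyl-directed epoxidation should touch only the allylic C10=C1 alkene and leave the remote C4=C5 alkene; the new stereocentres are erased in step 4.

Step 3
Reactants: 3 (±)-1,5-dimethyl-9-oxabicyclo[6.1.0]non-4-en-2-ol
Product: 4 (±)-1,5-dimethyl-9-oxabicyclo[6.1.0]non-4-en-2-one
Conditions: DMP, pyridine, CH2Cl2, 0 °C to rt
Reagents that add atoms: none
Why: Periodinane oxidation of the secondary alcohol under non-basic conditions should keep the epoxide and avoid moving the β,γ-alkene into conjugation.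

Step 4
Reactants: 4 (±)-1,5-dimethyl-9-oxabicyclo[6.1.0]non-4-en-2-one
Product: 5 2,6-dimethylcyclooct-5-ene-1,3-dione (racemic at C2, enolisable)
Conditions: Pd(PPh3)4 (cat.), 1,2-bis(diphenylphosphino)ethane, toluene, 80 °C
Reagents that add atoms: none
Why: Zerovalent palladium opens the α,β-epoxy ketone at the α-carbon–oxygen bond and β-hydride elimination gives the enol of the 1,3-dione, the known isomerisation of α,β-epoxy ketones to β-diketones; the β-carbon carries the hydrogen this needs.

Step 5
Reactants: 5 2,6-dimethylcyclooct-5-ene-1,3-dione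
Product: 6 (4S)-4-hydroxy-2,6-dimethylcyclooct-5-ene-1,3-dione (C2 epimers and enol forms; the carbinol carbon is C6 of the target numbering, epimeric to the target)
Conditions: LDA (2.2 equiv), THF, −78 to −40 °C; (camphorsulfonyl)oxaziridine (the enantiomer that gives the (4S)-alcohol), −78 °C; aq. NH4Cl
Reagents that add atoms: (camphorsulfonyl)oxaziridine (configuration not encoded in the SMILES), CC1(C)C2CCC13CS(=O)(=O)N4OC34C2
Why: Enolate hydroxylation with an N-sulfonyloxaziridine: the second deprotonation of the dione should occur at the allylic α'-methylene, the dianion reacts at that carbon, and the chiral reagent differentiates its enantiotopic faces to set C6.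

Step 6
Reactants: 6 (4S)-4-hydroxy-2,6-dimethylcyclooct-5-ene-1,3-dione
Product: 7 (3aS)-5,9-dimethyl-6,7-dihydro-3aH-cycloocta[d][1,3]dioxole-2,8-dione (cyclic carbonate joining O6 to the C7 enol oxygen; enone C1(=O)–C10(CH3)=C7)
Conditions: 1,1'-carbonyldiimidazole, CH2Cl2, 0 °C to rt
Reagents that add atoms: 1,1'-carbonyldiimidazole, O=C(n1ccnc1)n1ccnc1
Why: Carbonylation of an alcohol and the enol of a vinylogous acid: the C6 imidazolide can reach only the C7 enol oxygen (five-membered ring), so the carbonate fixes the enol double bond at C7=C10 and holds O6 in the enone plane.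

Step 7
Reactants: 7 (3aS)-5,9-dimethyl-6,7-dihydro-3aH-cycloocta[d][1,3]dioxole-2,8-dione
Product: 8 (4R,5S,6S)-4,5-epoxide of 7 (6-epi epoxy cyclooctenone enol carbonate; cis-fused epoxide with its oxygen anti to O6)
Conditions: mCPBA, CH2Cl2, 0 °C
Reagents that add atoms: 3-chloroperoxybenzoic acid, OOC(=O)c1cccc(Cl)c1
Why: Prilezhaev epoxidation should take the electron-rich trisubstituted alkene in preference to the electron-poor enol carbonate; in the carbonate-locked ring only the outer face of C4=C5 is open, which puts the epoxide oxygen anti to O6 and sets C4 and C5 as in the target.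

Step 8
Reactants: 8 (4R,5S,6S)-6-epi epoxy cyclooctenone enol carbonate, 9 2,2-dimethyl-1,3-dioxole
Product: 12 (4R,5S,6S,8R,9R,10S)-4,5-epoxy-6-hydroxy-8,9-(isopropylidenedioxy)-4,10-dimethylcyclodecane-1,7-dione, via cyclobutane photoadduct 10 (not isolated), via cyclobutane-6,7-diol 11 (not isolated)
Conditions: 9 (10 equiv), hν (λ > 300 nm, Pyrex), MeCN, −40 °C; remove excess 9; K2CO3, THF–H2O (4:1), 0 °C; pH 7 buffer
Reagents that add atoms: none
Why: This is a de Mayo sequence, the [2+2] photocycloaddition of a cyclic β-acyloxy enone to an alkene followed by retro-aldol ring expansion, run here on an eight-membered enol carbonate. Excitation and intersystem crossing give the enone triplet, which adds to the electron-rich dioxole through a 1,4-diradical that closes by radical recombination to cyclobutane 10 (new bonds C7–C8 and C9–C10). Hydrolysis of the strained carbonate with loss of CO2 frees the C7 cyclobutanol in 11, whose alkoxide expels the C1 enolate by retro-aldol cleavage of C7–C10, so the four- and eight-membered rings merge into the ten-membered ring by a strain-driven two-carbon expansion and not by a cyclisation. The carbonate fixes the enol double bond at C7=C10, so ring expansion can only occur between C7 and C10, and the symmetrical dioxole raises no regiochemical question. C9 is set by the face of attack: the carbonate holds O6 in the enone plane and the C3–C5 bridge covers one face, so the dioxole should add to the other, the face anti to the C6–O bond and the only one that leaves the carbonate cis-fused, with the dioxolane turned away from the carbocycle (cis-anti-cis). C8 is cis to C9 because both come from the ring of the dioxole. C10 is set on protonation of the enolate and remains enolisable beside C1, so it is expected to settle as the epimer drawn. Low temperature is used against E/Z isomerisation of the excited enone, and cold, brief base contact against β-elimination of the C9 oxygen and epimerisation at C8.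

Step 9
Reactants: 13 allyl 2-(diethoxyphosphoryl)acetate, 14 1-[(chloromethoxy)methyl]-4-methoxybenzene (4-methoxybenzyl chloromethyl ether)
Product: 15 allyl 2-(diethoxyphosphoryl)-3-[(4-methoxybenzyl)oxy]propanoate (racemic)
Conditions: NaH, THF, 0 °C to rt
Reagents that add atoms: none
Why: C-Alkylation of the sodium phosphonoacetate with a reactive α-chloro ether should introduce C13 with its oxygen already protected as a PMB ether.

Step 10
Reactants: 15 allyl 2-(diethoxyphosphoryl)-3-[(4-methoxybenzyl)oxy]propanoate
Product: 16 2-(diethoxyphosphoryl)-3-[(4-methoxybenzyl)oxy]propanoic acid (racemic)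
Conditions: Pd(PPh3)4 (cat.), morpholine, THF, rt; aq. citric acid work-up
Reagents that add atoms: none
Why: Allyl transfer to morpholine through a π-allylpalladium complex frees the acid without a base strong enough to eliminate the β-alkoxy group.

Step 11
Reactants: 12 (4R,5S,6S,8R,9R,10S)-4,5-epoxy-6-hydroxy-8,9-(isopropylidenedioxy)-4,10-dimethylcyclodecane-1,7-dione, 16 2-(diethoxyphosphoryl)-3-[(4-methoxybenzyl)oxy]propanoic acid
Product: 17 (4R,5S,6R,8R,9R,10S)-4,5-epoxy-8,9-(isopropylidenedioxy)-4,10-dimethyl-1,7-dioxocyclodecan-6-yl 2-(diethoxyphosphoryl)-3-[(4-methoxybenzyl)oxy]propanoate (C6 now as in the target; both epimers at the phosphonate carbon)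
Conditions: PPh3, DIAD, toluene, 0 °C to rt
Reagents that add atoms: none
Why: Mitsunobu esterification: the activated C6 hydroxyl, α to the C7 ketone, should be displaced by the carboxylate with inversion, which turns the 6-epi alcohol into the C6 configuration of the target while attaching the phosphonate.

Step 12
Reactants: 17 C6 phosphonate ester
Product: 18 (4R,5S,6S,8S,9R,10S)-4,5-epoxy-8,9-(isopropylidenedioxy)-13-[(4-methoxybenzyl)oxy]-1-oxogermacr-7(11)-en-12,6-olide
Conditions: LiCl, i-Pr2NEt, MeCN, rt
Reagents that add atoms: none
Why: Intramolecular Horner–Wadsworth–Emmons olefination in its lithium chloride/amine variant: the phosphonate carbanion should add to the adjacent C7 ketone (five-membered ring) and not to the remote C1 ketone, and the weak base spares C8, C10 and the epoxide.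

Step 13
Reactants: 18 13-O-PMB butenolide acetonide
Product: 19 (4R,5S,6S,8S,9R,10S)-4,5-epoxy-13-hydroxy-8,9-(isopropylidenedioxy)-1-oxogermacr-7(11)-en-12,6-olide
Conditions: DDQ, CH2Cl2–pH 7 buffer (10:1), 0 °C to rt
Reagents that add atoms: none
Why: Oxidative cleavage of the PMB ether; no other electron-rich arene or alkene is present, and buffering protects the epoxide and the acetonide.

Step 14
Reactants: 19 13-hydroxy butenolide acetonide
Product: 20 (4R,5S,6S,8S,9R,10S)-13-acetoxy-4,5-epoxy-8,9-(isopropylidenedioxy)-1-oxogermacr-7(11)-en-12,6-olide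
Conditions: Ac2O, pyridine, DMAP (cat.), CH2Cl2, 0 °C
Reagents that add atoms: acetic anhydride, CC(=O)OC(C)=O
Why: Acetylation of the only free hydroxyl.

Step 15
Reactants: 20 13-acetoxy butenolide acetonide
Product: 21 (4R,5S,6S,8S,9R,10S)-13-acetoxy-4,5-epoxy-8,9-dihydroxy-1-oxogermacr-7(11)-en-12,6-olide (cis-8,9-diol)
Conditions: AcOH–H2O–THF (4:1:1), 35 °C
Reagents that add atoms: none
Why: Acid hydrolysis of the isopropylidene ketal; weak acid and short contact are chosen because the trisubstituted epoxide is the competing acid-labile group.

Step 16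
Reactants: 21 cis-8,9-diol, 22 methacrylic acid
Product: 23 (4R,5S,6S,8R,9R,10S)-13-acetoxy-4,5-epoxy-9-hydroxy-8-(methacryloyloxy)-1-oxogermacr-7(11)-en-12,6-olide (CNP0185951.2)
Conditions: PPh3, DIAD, THF, 0 °C to rt
Reagents that add atoms: none
Why: Mitsunobu esterification of the cis-diol: the C8 hydroxyl, allylic to the butenolide double bond and so the better SN2 site, should be displaced by methacrylate with inversion, while the more hindered C9 hydroxyl next to C10 stays free; a cis-diol cannot close to an epoxide instead.

## Compound list

1 | 1,5-dimethylcycloocta-1,5-diene | CC1=CCCC(C)=CCC1 | starting material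
2 | (±)-2,6-dimethylcycloocta-2,6-dien-1-ol | CC1=CCCC(C)=CCC1O | intermediate
3 | (±)-1,5-dimethyl-9-oxabicyclo[6.1.0]non-4-en-2-ol, hydroxyl syn to epoxide oxygen (racemate, one enantiomer drawn) | O[C@@H]1CC=C(C)CC[C@@H]2O[C@]12C | intermediate
4 | (±)-1,5-dimethyl-9-oxabicyclo[6.1.0]non-4-en-2-one (racemate, one enantiomer drawn) | O=C1CC=C(C)CC[C@@H]2O[C@]12C | intermediate
5 | 2,6-dimethylcyclooct-5-ene-1,3-dione | CC1C(=O)CC=C(C)CCC1=O | intermediate
6 | (4S)-4-hydroxy-2,6-dimethylcyclooct-5-ene-1,3-dione | CC1C(=O)[C@@H](O)C=C(C)CCC1=O | intermediate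
7 | (3aS)-5,9-dimethyl-6,7-dihydro-3aH-cycloocta[d][1,3]dioxole-2,8-dione | CC1=C2OC(=O)O[C@H]2C=C(C)CCC1=O | intermediate
8 | (4R,5S,6S)-4,5-epoxide of 7 (6-epi epoxy cyclooctenone enol carbonate) | CC1=C2OC(=O)O[C@H]2[C@@H]2O[C@]2(C)CCC1=O | intermediate
9 | 2,2-dimethyl-1,3-dioxole | CC1(C)OC=CO1 | starting material
10 | cyclobutane photoadduct (C7–C8 and C9–C10 formed; cis-anti-cis; 6,7-carbonate and 8,9-acetonide) | C[C@]12[C@H]3OC(C)(C)O[C@H]3[C@@]24OC(=O)O[C@H]4[C@@H]5O[C@]5(C)CCC1=O | intermediate
11 | cyclobutane-6,7-diol (carbonate hydrolysed) | C[C@]12[C@H]3OC(C)(C)O[C@H]3[C@]2(O)[C@@H](O)[C@@H]4O[C@]4(C)CCC1=O | intermediate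
12 | (4R,5S,6S,8R,9R,10S)-4,5-epoxy-6-hydroxy-8,9-(isopropylidenedioxy)-4,10-dimethylcyclodecane-1,7-dione (6-epi; cis acetonide) | C[C@H]1[C@H]2OC(C)(C)O[C@H]2C(=O)[C@@H](O)[C@@H]2O[C@]2(C)CCC1=O | intermediate
13 | allyl 2-(diethoxyphosphoryl)acetate | C=CCOC(=O)CP(=O)(OCC)OCC | starting material
14 | 1-[(chloromethoxy)methyl]-4-methoxybenzene | COc1ccc(COCCl)cc1 | starting material
15 | allyl 2-(diethoxyphosphoryl)-3-[(4-methoxybenzyl)oxy]propanoate | C=CCOC(=O)C(COCc1ccc(OC)cc1)P(=O)(OCC)OCC | intermediate
16 | 2-(diethoxyphosphoryl)-3-[(4-methoxybenzyl)oxy]propanoic acid | OC(=O)C(COCc1ccc(OC)cc1)P(=O)(OCC)OCC | intermediate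
17 | (4R,5S,6R,8R,9R,10S)-C6 phosphonate ester of the ten-membered diketone | C[C@H]1[C@H]2OC(C)(C)O[C@H]2C(=O)[C@H](OC(=O)C(COCc3ccc(OC)cc3)P(=O)(OCC)OCC)[C@@H]2O[C@]2(C)CCC1=O | intermediate
18 | (4R,5S,6S,8S,9R,10S)-4,5-epoxy-8,9-(isopropylidenedioxy)-13-[(4-methoxybenzyl)oxy]-1-oxogermacr-7(11)-en-12,6-olide | C[C@H]1[C@H]2OC(C)(C)O[C@H]2C2=C(COCc3ccc(OC)cc3)C(=O)O[C@@H]2[C@@H]2O[C@]2(C)CCC1=O | intermediate
19 | (4R,5S,6S,8S,9R,10S)-4,5-epoxy-13-hydroxy-8,9-(isopropylidenedioxy)-1-oxogermacr-7(11)-en-12,6-olide | C[C@H]1[C@H]2OC(C)(C)O[C@H]2C2=C(CO)C(=O)O[C@@H]2[C@@H]2O[C@]2(C)CCC1=O | intermediate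
20 | (4R,5S,6S,8S,9R,10S)-13-acetoxy-4,5-epoxy-8,9-(isopropylidenedioxy)-1-oxogermacr-7(11)-en-12,6-olide | C[C@H]1[C@H]2OC(C)(C)O[C@H]2C2=C(COC(C)=O)C(=O)O[C@@H]2[C@@H]2O[C@]2(C)CCC1=O | intermediate
21 | (4R,5S,6S,8S,9R,10S)-13-acetoxy-4,5-epoxy-8,9-dihydroxy-1-oxogermacr-7(11)-en-12,6-olide | C[C@H]1[C@@H](O)[C@@H](O)C2=C(COC(C)=O)C(=O)O[C@@H]2[C@@H]2O[C@]2(C)CCC1=O | intermediate
22 | methacrylic acid | C=C(C)C(=O)O | starting material
23 | (4R,5S,6S,8R,9R,10S)-13-acetoxy-4,5-epoxy-9-hydroxy-8-(methacryloyloxy)-1-oxogermacr-7(11)-en-12,6-olide (CNP0185951.2) | C=C(C)C(=O)O[C@@H]1C2=C(COC(C)=O)C(=O)O[C@@H]2[C@@H]2O[C@]2(C)CCC(=O)[C@@H](C)[C@H]1O | target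

## Step count and least certain steps

Total step count: 16. Longest linear sequence: 14 steps (steps 1–8 and 11–16, from 1 to 23); steps 9 and 10 form a two-step side branch.

**Step 8 (key step).** The most likely failure is loss of orientation control in the cycloaddition: the dioxolane turns over the carbocycle, or a trans-fused adduct forms after E/Z isomerisation of the excited enone. Because the carbonate dictates the face, either event delivers the C9 epimer. β-Elimination of the C9 oxygen from the newly formed C1 enolate during the base treatment is the second concern.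
Fallback: it sets out from 5 and returns at 17. The sense at C9 is reversed by using the antipodal alcohol.
- Hydroxylation of 5 with the oxaziridine enantiomer opposite to that chosen in step 5 should give (4R)-4-hydroxy-2,6-dimethylcyclooct-5-ene-1,3-dione F1.
- Hydroxyl-directed epoxidation (VO(acac)2, t-BuOOH) should give the syn epoxy alcohol F2, as is usual for cyclooct-2-enols.
- Carbonyldiimidazole closes the natural-C6 epoxy enol carbonate F3.
- The same irradiation and hydrolysis then pass through the cis-syn-cis photoadduct F4 to the 6-hydroxy diketone of natural C6 configuration F5.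
- F5 is esterified with 16 by a carbodiimide (retention) to rejoin the route at 17.

**Step 5.** Deprotonation at C8 instead of the allylic methylene, or weak face discrimination by the oxaziridine, would give regioisomers or low enantiomeric purity.
Fallback: it sets out from 5 and returns at 6. Hydroxylation with achiral 2-(phenylsulfonyl)-3-phenyloxaziridine gives the racemic alcohol F6. Lipase-mediated acylation with vinyl acetate then converts the (4R)-enantiomer into its acetate F7 and leaves (4S)-6, which is separated.

**Step 11.** The alkoxyphosphonium ion at the hindered ring carbinol may not be displaced, or may eliminate or enolise toward C6, so the inversion fails or C6 is scrambled.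
Fallback: it sets out from 12 and returns at 17. The alcohol is converted into the 6-O-methanesulfonate F8 (MsCl, Et3N), and the α-keto sulfonate is displaced with the cesium salt of 16 in DMF (SN2, inversion).

**Step 15.** Acid-catalysed opening of the epoxide (hydrolysis or transannular participation of the C1 carbonyl) may compete with ketal hydrolysis.
Fallback: it sets out from 8 and returns at 21. No acid-labile diol protection is used.
- Irradiation of 8 with vinylene carbonate (1,3-dioxol-2-one) gives the bis-carbonate photoadduct F9.
- The aqueous K2CO3 treatment removes both carbonates and gives the 6,8,9-triol diketone F10.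
- Di-tert-butylsilyl bis(triflate) with 2,6-lutidine should bridge only the cis-8,9-diol (silylene F11).
- The sequence of steps 11–14 is run on F11: Mitsunobu ester F12, butenolide PMB ether F13, C13 alcohol F14, C13 acetate F15.
- HF·pyridine releases diol 21 with no ketal hydrolysis.

**Step 16.** Poor discrimination between the C8 and C9 hydroxyls, or a stable dioxaphosphorane that does not open, would give mixtures or no ester.
Fallback: it sets out from 21 and returns at 23.
- SOCl2 and Et3N give the cyclic sulfite F16.
- RuCl3 (cat.) and NaIO4 give the cyclic sulfate F17.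
- Cesium methacrylate in DMF opens the sulfate at the allylic C8 with inversion, giving the C9 sulfate monoester cesium salt F18.
- Catalytic H2SO4 with one equivalent of water in THF hydrolyses the sulfate ester to 23.

## Further compounds

F1 | step 8 | (4R)-4-hydroxy-2,6-dimethylcyclooct-5-ene-1,3-dione | CC1C(=O)[C@H](O)C=C(C)CCC1=O
F2 | step 8 | (4R,5S,6R)-4,5-epoxy-6-hydroxy dione (epoxide oxygen syn to O6) | CC1C(=O)[C@H](O)[C@@H]2O[C@]2(C)CCC1=O
F3 | step 8 | epoxy cyclooctenone enol carbonate with the natural C6 configuration | CC1=C2OC(=O)O[C@@H]2[C@@H]2O[C@]2(C)CCC1=O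
F4 | step 8 | cis-syn-cis cyclobutane photoadduct of F3 and 9 | C[C@@]12[C@H]3OC(C)(C)O[C@H]3[C@]24OC(=O)O[C@@H]4[C@@H]5O[C@]5(C)CCC1=O
F5 | step 8 | 4,5-epoxy-6-hydroxy-8,9-(isopropylidenedioxy)-4,10-dimethylcyclodecane-1,7-dione with the natural C6 configuration | C[C@H]1[C@H]2OC(C)(C)O[C@H]2C(=O)[C@H](O)[C@@H]2O[C@]2(C)CCC1=O
F6 | step 5 | (±)-4-hydroxy-2,6-dimethylcyclooct-5-ene-1,3-dione | CC1C(=O)C(O)C=C(C)CCC1=O
F7 | step 5 | (4R)-4-acetoxy-2,6-dimethylcyclooct-5-ene-1,3-dione | CC1C(=O)[C@H](OC(C)=O)C=C(C)CCC1=O
F8 | step 11 | 6-O-methanesulfonate of 12 | C[C@H]1[C@H]2OC(C)(C)O[C@H]2C(=O)[C@@H](OS(C)(=O)=O)[C@@H]2O[C@]2(C)CCC1=O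
F9 | step 15 | bis-carbonate cyclobutane photoadduct of 8 and vinylene carbonate | C[C@]12[C@H]3OC(=O)O[C@H]3[C@@]24OC(=O)O[C@H]4[C@@H]5O[C@]5(C)CCC1=O
F10 | step 15 | 4,5-epoxy-6,8,9-trihydroxy-4,10-dimethylcyclodecane-1,7-dione (6-epi, cis-8,9-diol) | C[C@H]1[C@@H](O)[C@@H](O)C(=O)[C@@H](O)[C@@H]2O[C@]2(C)CCC1=O
F11 | step 15 | 8,9-O-di-tert-butylsilylene derivative of F10 | C[C@H]1[C@H]2O[Si](C(C)(C)C)(C(C)(C)C)O[C@H]2C(=O)[C@@H](O)[C@@H]2O[C@]2(C)CCC1=O
F12 | step 15 | C6 phosphonate ester of the silylene diketone (C6 inverted) | C[C@H]1[C@H]2O[Si](C(C)(C)C)(C(C)(C)C)O[C@H]2C(=O)[C@H](OC(=O)C(COCc3ccc(OC)cc3)P(=O)(OCC)OCC)[C@@H]2O[C@]2(C)CCC1=O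
F13 | step 15 | 8,9-O-di-tert-butylsilylene 13-O-PMB butenolide | C[C@H]1[C@H]2O[Si](C(C)(C)C)(C(C)(C)C)O[C@H]2C2=C(COCc3ccc(OC)cc3)C(=O)O[C@@H]2[C@@H]2O[C@]2(C)CCC1=O
F14 | step 15 | 8,9-O-di-tert-butylsilylene 13-hydroxy butenolide | C[C@H]1[C@H]2O[Si](C(C)(C)C)(C(C)(C)C)O[C@H]2C2=C(CO)C(=O)O[C@@H]2[C@@H]2O[C@]2(C)CCC1=O
F15 | step 15 | 8,9-O-di-tert-butylsilylene 13-acetoxy butenolide | C[C@H]1[C@H]2O[Si](C(C)(C)C)(C(C)(C)C)O[C@H]2C2=C(COC(C)=O)C(=O)O[C@@H]2[C@@H]2O[C@]2(C)CCC1=O
F16 | step 16 | 8,9-cyclic sulfite of 21 (both sulfur epimers) | C[C@H]1[C@H]2OS(=O)O[C@H]2C2=C(COC(C)=O)C(=O)O[C@@H]2[C@@H]2O[C@]2(C)CCC1=O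
F17 | step 16 | 8,9-cyclic sulfate of 21 | C[C@H]1[C@H]2OS(=O)(=O)O[C@H]2C2=C(COC(C)=O)C(=O)O[C@@H]2[C@@H]2O[C@]2(C)CCC1=O
F18 | step 16 | cesium 9-O-sulfate of 23 | C=C(C)C(=O)O[C@@H]1C2=C(COC(C)=O)C(=O)O[C@@H]2[C@@H]2O[C@]2(C)CCC(=O)[C@@H](C)[C@H]1OS(=O)(=O)[O-].[Cs+]
A1 | alternative 1 | 9-O-triethylsilyl ether of the target | C=C(C)C(=O)O[C@@H]1C2=C(COC(C)=O)C(=O)O[C@@H]2[C@@H]2O[C@]2(C)CCC(=O)[C@@H](C)[C@H]1O[Si](CC)(CC)CC
A2 | alternative 2 | (4Z)-cyclodecenone butenolide, 8-O-triethylsilyl and 9-O-tert-butyldimethylsilyl ethers | CC[Si](CC)(CC)O[C@@H]1C2=C(COC(C)=O)C(=O)O[C@@H]2/C=C(/C)CCC(=O)[C@@H](C)[C@H]1O[Si](C)(C)C(C)(C)C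
A3 | alternative 3 | macrocyclic 8,9-diol with 1-O-(4-methoxybenzyl) ether | O[C@@H]1C2=C(COC(C)=O)C(=O)O[C@@H]2[C@@H]2O[C@]2(C)CC[C@H](OCc3ccc(OC)cc3)[C@@H](C)[C@H]1O
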